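**Target: synthesis proposal with ring C closed by fluoride displacement at C8a**

## Analysis of the target

The target is a flavan-3-ol: a 3,4-dihydro-2H-1-benzopyran in which the phloroglucinol-type ring A is fused to the dihydropyran ring C (O1, C2, C3, C4, C4a, C8a). Ring B (a catechol) sits on C2, a hydroxyl on C3, a free phenol on C5 and a 3,4,5-trihydroxybenzoyl ester on O7. There are two adjacent stereocentres, C2 (R) and C3 (S), in the 2,3-trans relation. Written as the open chain ArB–CH(O)–CH(O)–CH2–ArA, this is the erythro (1R,2S) pattern.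

The sensitive groups are the phenolic ester (cleaved or transferred by bases and nucleophiles), six oxidation-prone phenols, and the benzylic C2–O1 ether, which ionises under acid because ring B stabilises the cation, so that C2 can epimerise.

The synthesis has three problems. The first is the absolute and relative configuration at C2 and C3. The second is telling O7 apart from the nearly equivalent O5, and from O3 and the ring B phenols, so that only O7 is acylated. The third is freeing every other hydroxyl at the end without harming the ester.

The strategy rests on one feature. O1 joins the benzylic C2 to ring A carbon C8a, which is not a stereocentre. If C8a carries fluorine, an acyclic chain that already holds both stereocentres can be closed to ring C by forming O1–C8a, with no bond to C2 or C3 made or broken. The same fluorine, with a benzyl ether at O5 and a bulky silyl ether at O7, makes the three oxygenated ring A positions different from the first steps on.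

## Retrosynthetic reasoning

**17 from 16.** The last disconnection cuts the seven O–benzyl bonds of 16. A phenolic ester tolerates neither acidic nor basic deprotection, so every hydroxyl other than O7 is carried as a benzyl ether, and one neutral hydrogenolysis releases 17.

**16 from 14 and 15.** The ester C–O bond at O7 is cut next. Phenol 14 has a single free hydroxyl, so the acylation site is unambiguous. The galloyl unit comes from acid 15 and is introduced late, because an aryl ester would survive neither the organolithium step nor the hydride base of the ring closure.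

**14 from 13.** The Si–O7 bond is cut. The silyl ether is the only group in 13 that fluoride removes, so O7 alone is revealed. This is why O5 and O7 have to differ from the start.

**13 from 11 through 12.** The key disconnection is O1–C8a.
- Cutting O1–C2 instead would place ring closure at the ionisable benzylic stereocentre.
- Cutting C4–C4a would leave open which ortho position of ring A reacts.
- At O1–C8a the fluorine marks the carbon, and the forward step breaks only an O–H bond.

The forward reaction must deliver the alkoxide 12 of the C2 hydroxyl to the fluorinated carbon. O3 has to be masked, otherwise a five-membered ring could form.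

**11 from 10 from 9.** These are protecting-group adjustments. O3 is benzylated after the fragment union. O2 carries a temporary tetrahydropyranyl acetal, chosen because it cannot migrate to the neighbouring alkoxide during benzylation (a silyl ether could). It also leaves under mild acid that spares the aryl silyl ether, which fluoride would not spare.

**9 from 3 (through 8) and 7.** The C4–C4a bond is cut into a ring A aryl anion 8 and the terminal carbon of epoxide 7. This is the convergent union of the two halves. The C3–O bond is not touched, so the C3 configuration carries over. In 3 the only ring hydrogen flanked by fluorine and the benzyloxy group is the one that becomes C4a, and the other two lie next to the bulky silyl ether.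

**7 from 6 from 5 from 4.** Both stereocentres come from a Sharpless kinetic-resolution epoxidation of the racemic allylic alcohol 5. It selects one carbinol enantiomer (future C2) and creates the oxirane centre (future C3) in the erythro sense. Alcohol 5 comes from 1,2-addition of a vinyl-metal nucleophile to aldehyde 4.

**3 from 2 from 1.** The symmetric diphenol 1 is differentiated by one benzylation and one silylation.

## Alternatives that were turned down

**Alternative 1:** Disconnection at C2–C3. The sulfonium ylide from ring B benzyl bromide A2 and the chiral sulfide A3 (trans-2,5-dimethylthiolane, drawn as the (2R,5R) form; its enantiomer would be taken if the ylide model calls for it) adds, under hydroxide base, to the ring A arylacetaldehyde A1. The product is the trans epoxide A4. Removal of the allyl group and opening of the epoxide at the benzylic carbon by the phenol, with inversion, would then give the 2,3-trans flavan-3-ol.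
- For it: it is the most convergent plan. Both stereocentres arise in the fragment union, and no material is lost to a resolution. On these points it is stronger than the chosen route.
- Against it: A1 is an enolisable, electron-rich arylacetaldehyde that is likely to enolise and self-condense under hydroxide, and this ylide chemistry is at its best with non-enolisable aromatic aldehydes. A2 gives a donor-substituted, less stabilised ylide. The later ring closure makes the O1–C2 bond at a carbon with strong cationic character, so the C2 configuration is at risk. Three kinds of protecting group must be removed in sequence, one of them by acid.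
- Comparison: the chosen route pays with a resolution and a longer linear sequence. In return, its enantiopurity comes from a reaction of predictable sense, and its ring closure cannot disturb either stereocentre.

**Alternative 2:** Disconnection of C3–C4 and O1–C2 in one cycloaddition. Under a chiral BINOL-derived phosphoric acid, the 2,6-dihydroxybenzyl alcohol A5 (gallate ester already in place) would lose water to an ortho-quinone methide, which adds the (E)-enol carbonate A6 to give flavan A7.
- For it: it is by far the shortest plan. The ester is present from the start, the 5-hydroxyl is free without any differentiation, and carbonate and benzyl groups fall together in the final hydrogenolysis. In step economy it clearly beats the chosen route.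
- Against it: the dienophile has two donors that direct oppositely. The aryl group favours bonding of the quinone methide carbon to the oxygen-bearing alkene carbon, which is the desired sense. The carbonate oxygen favours the other sense. An enol carbonate is also a weak nucleophile for this inverse-demand addition. A stepwise path through a benzylic cation could erode the trans relation. Control of the face by the acid catalyst has no close precedent for this pair, and the acyloxy group para to the benzylic carbon makes quinone methide formation harder.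
- Comparison: the whole synthesis would rest on one unprecedented step that has to set regiochemistry, relative and absolute configuration together. The chosen route spreads these tasks over reactions with known behaviour.

**Alternative 3:** Disconnection at C4–C4a. Gold trichloride A10 (AuCl3, trivalent gold) together with silver trifluoromethanesulfonate A11 (AgOTf) would activate the terminal epoxide of the aryl ether A8, so that ring A attacks the epoxide methylene and gives the flavan-3-ol A9.
- For it: it draws on the same epoxy alcohol chirality as 6 and releases the C3 hydroxyl directly. It needs no cryogenic organolithium step. On the last point it is stronger than the chosen route.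
- Against it: the aryl benzylic ether O1–C2 must first be made at an electron-rich benzylic carbon without loss of configuration. The same bond can then ionise under the Lewis-acidic conditions that A10 and A11 create for the cyclisation. Ring A offers two ortho positions, and only the difference between a carbonate and a silyl ether steers the attack. The epoxide may rearrange to a carbonyl compound or be attacked at its inner carbon.
- Comparison: in the chosen route the position of fluorine fixes the ring A regiochemistry. The closure is run under basic conditions, under which the benzylic centre does not ionise. The step count is similar.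

Key step: step 9

## Route

Remark: acetal 7 and its successors 9 and 10 are carried as a mixture of two epimers at the acetal carbon of the oxane ring; this centre disappears in step 8.

Step 1
Reactants: 1 5-fluororesorcinol (5-fluorobenzene-1,3-diol)
Product: 2 3-(benzyloxy)-5-fluorophenol
Conditions: BnBr (0.5 equiv), K2CO3, acetone, reflux; unreacted 1 recovered
Reagents that add atoms: benzyl bromide, BrCc1ccccc1
Why: Williamson monoetherification of a symmetric diphenol; a twofold excess of the diol should keep the dibenzyl ether minor, and 2 should separate from recovered 1 and the diether because the three differ by one free hydroxyl each.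

Step 2
Reactants: 2 3-(benzyloxy)-5-fluorophenol
Product: 3 [3-(benzyloxy)-5-fluorophenoxy]tri(propan-2-yl)silane
Conditions: iPr3SiCl, imidazole, DMF, rt
Reagents that add atoms: chlorotri(propan-2-yl)silane, CC(C)[Si](Cl)(C(C)C)C(C)C
Why: Imidazole-promoted silylation of a phenol; the bulky silyl ether later shields its two neighbouring ring positions from lithiation and is the only fluoride-labile group of the route.

Step 3
Reactants: 4 3,4-bis(benzyloxy)benzaldehyde
Product: 5 rac-1-[3,4-bis(benzyloxy)phenyl]prop-2-en-1-ol
Conditions: CH2=CHMgBr, THF, 0 °C; aq NH4Cl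
Reagents that add atoms: vinylmagnesium bromide, C=C[Mg]Br
Why: Grignard 1,2-addition to a non-enolisable aryl aldehyde; the carbinol is formed racemic and is resolved in the next step.

Step 4
Reactants: 5 rac-1-[3,4-bis(benzyloxy)phenyl]prop-2-en-1-ol
Product: 6 (R)-[3,4-bis(benzyloxy)phenyl][(2S)-oxiran-2-yl]methanol
Conditions: Ti(OiPr)4 (10 mol %), D-(−)-diisopropyl tartrate (15 mol %), t-BuOOH (0.45 equiv), 4 Å MS, CH2Cl2, −20 °C
Reagents that add atoms: tert-butyl hydroperoxide, CC(C)(C)OO
Why: Sharpless kinetic-resolution epoxidation; with the (2S,3S)-tartrate the (S)-enantiomer of 5 should react much faster and take oxygen on the face that gives the erythro epoxy alcohol, so the catalyst selects the future C2 and sets the future C3 (the carbinol descriptor changes from S to R only because oxiranyl outranks aryl). The (R)-enantiomer of 5 stays behind, and the substoichiometric oxidant favours high enantiopurity of 6.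

Step 5
Reactants: 6 (R)-[3,4-bis(benzyloxy)phenyl][(2S)-oxiran-2-yl]methanol
Product: 7 2-{(R)-[3,4-bis(benzyloxy)phenyl][(2S)-oxiran-2-yl]methoxy}oxane
Conditions: 3,4-dihydro-2H-pyran, PPTS (cat.), CH2Cl2, 0 °C to rt
Reagents that add atoms: 3,4-dihydro-2H-pyran, C1=COCCC1
Why: Acid-catalysed acetalisation under conditions mild enough for the terminal epoxide; the acetal tolerates organolithium and hydride bases and, unlike a silyl ether, cannot migrate to a neighbouring alkoxide.

Step 6
Reactants: 3 [3-(benzyloxy)-5-fluorophenoxy]tri(propan-2-yl)silane; 7 2-{(R)-[3,4-bis(benzyloxy)phenyl][(2S)-oxiran-2-yl]methoxy}oxane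
Product: 9 (1R,2S)-1-[3,4-bis(benzyloxy)phenyl]-3-[2-(benzyloxy)-6-fluoro-4-{[tri(propan-2-yl)silyl]oxy}phenyl]-1-(oxan-2-yloxy)propan-2-ol, via aryllithium 8 (not isolated)
Conditions: 3 (1.5 equiv), n-BuLi, THF, −78 °C, 1 h; then 7, BF3·OEt2, −78 °C; aq NaHCO3
Reagents that add atoms: none
Why: Directed ortho-lithiation at the one ring C–H flanked by fluorine (inductive acidification) and the benzyloxy group (coordination), the other two being blocked by the silyl ether; the BF3-activated epoxide is then opened by SN2 attack at its unhindered terminal carbon, so the C–O bond of the future C3 stays intact. Keeping −78 °C throughout should prevent loss of LiF from 8.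

Step 7
Reactants: 9 (1R,2S)-1-[3,4-bis(benzyloxy)phenyl]-3-[2-(benzyloxy)-6-fluoro-4-{[tri(propan-2-yl)silyl]oxy}phenyl]-1-(oxan-2-yloxy)propan-2-ol
Product: 10 2-{(1R,2S)-2-(benzyloxy)-1-[3,4-bis(benzyloxy)phenyl]-3-[2-(benzyloxy)-6-fluoro-4-{[tri(propan-2-yl)silyl]oxy}phenyl]propoxy}oxane
Conditions: NaH, BnBr, Bu4NI (cat.), THF, 0 °C to rt
Reagents that add atoms: benzyl bromide, BrCc1ccccc1
Why: Williamson etherification of the secondary hydroxyl; the acetal on the neighbouring oxygen cannot migrate, and O-alkylation at 0 °C with the sodium counter-ion is expected to outrun five-ring fluoride displacement, which needs heat on this electron-rich arene.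

Step 8
Reactants: 10 2-{(1R,2S)-2-(benzyloxy)-1-[3,4-bis(benzyloxy)phenyl]-3-[2-(benzyloxy)-6-fluoro-4-{[tri(propan-2-yl)silyl]oxy}phenyl]propoxy}oxane
Product: 11 (1R,2S)-2-(benzyloxy)-1-[3,4-bis(benzyloxy)phenyl]-3-[2-(benzyloxy)-6-fluoro-4-{[tri(propan-2-yl)silyl]oxy}phenyl]propan-1-ol
Conditions: PPTS (0.2 equiv), MeOH/THF (3:1), 45 °C
Reagents that add atoms: none
Why: Acid-catalysed transacetalisation to methanol; ionisation takes place at the acetal carbon and not at the benzylic carbon, so the configuration is kept, and aryl silyl ethers resist weak acid (they are labile to base and fluoride instead), so the silyl group on O7 stays.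

Step 9
Reactants: 11 (1R,2S)-2-(benzyloxy)-1-[3,4-bis(benzyloxy)phenyl]-3-[2-(benzyloxy)-6-fluoro-4-{[tri(propan-2-yl)silyl]oxy}phenyl]propan-1-ol
Product: 13 (2R,3S)-3,5-bis(benzyloxy)-2-[3,4-bis(benzyloxy)phenyl]-7-{[tri(propan-2-yl)silyl]oxy}-3,4-dihydro-2H-1-benzopyran, via potassium alkoxide 12 (not isolated)
Conditions: KH (1.3 equiv), 18-crown-6 (1.3 equiv), THF, 0 °C, then 50 °C
Reagents that add atoms: none
Why: KH removes the only hydroxyl proton irreversibly to give alkoxide 12, whose oxygen adds to the fluorine-bearing ring A carbon C8a through a Meisenheimer-type σ-complex (or its concerted equivalent) that expels fluoride as KF. The closest known reaction type is the intramolecular SNAr etherification of 3-(2-fluoroaryl)propan-1-olates to chromans, which has been used for flavan-3-ols. Ring C closes in the 6-exo mode: the attacked carbon lies in the new six-membered ring and the leaving fluoride is outside it. No stereocentre is created; C2 and C3 keep their configuration because only the O–H bond is broken, so the erythro (1R,2S) chain becomes the (2R,3S) 2,3-trans flavan. The selectivity needed is six-ring closure through O2 and not five-ring closure through O3; it is secured because O3 is a benzyl ether and 12 has one nucleophilic oxygen, and the single C–F bond fixes the site on the arene. Reactivity rests on fluorine as the best SNAr leaving group and on both ring oxygens being meta to it, where they lie on nodal carbons of the developing cyclohexadienyl anion and act mainly by induction; 18-crown-6 frees the alkoxide from its counter-ion. The bulk of the triisopropylsilyl ether should suppress silyl transfer to the alkoxide, and an aryne is not expected because an alkoxide is too weak a base to remove the shielded proton ortho to fluorine.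

Step 10
Reactants: 13 (2R,3S)-3,5-bis(benzyloxy)-2-[3,4-bis(benzyloxy)phenyl]-7-{[tri(propan-2-yl)silyl]oxy}-3,4-dihydro-2H-1-benzopyran
Product: 14 (2R,3S)-3,5-bis(benzyloxy)-2-[3,4-bis(benzyloxy)phenyl]-3,4-dihydro-2H-1-benzopyran-7-ol
Conditions: Bu4NF, AcOH (1:1), THF, 0 °C
Reagents that add atoms: none
Why: Fluoride cleavage of an aryl silyl ether, driven by the Si–F bond and the good phenoxide leaving group; benzyl ethers are inert, and the acetic acid buffer protonates the phenoxide as it forms.

Step 11
Reactants: 14 (2R,3S)-3,5-bis(benzyloxy)-2-[3,4-bis(benzyloxy)phenyl]-3,4-dihydro-2H-1-benzopyran-7-ol; 15 3,4,5-tris(benzyloxy)benzoic acid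
Product: 16 (2R,3S)-3,5-bis(benzyloxy)-2-[3,4-bis(benzyloxy)phenyl]-3,4-dihydro-2H-1-benzopyran-7-yl 3,4,5-tris(benzyloxy)benzoate
Conditions: EDC·HCl, DMAP (0.3 equiv), CH2Cl2, rt
Reagents that add atoms: none
Why: Steglich esterification (carbodiimide activation with DMAP as acyl-transfer catalyst), a standard way to acylate phenols; 14 has one free hydroxyl, so only O7 can be esterified.

Step 12
Reactants: 16 (2R,3S)-3,5-bis(benzyloxy)-2-[3,4-bis(benzyloxy)phenyl]-3,4-dihydro-2H-1-benzopyran-7-yl 3,4,5-tris(benzyloxy)benzoate
Product: 17 (2R,3S)-2-(3,4-dihydroxyphenyl)-3,5-dihydroxy-3,4-dihydro-2H-1-benzopyran-7-yl 3,4,5-trihydroxybenzoate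
Conditions: H2 (1 atm), Pd(OH)2/C, THF/MeOH (1:1), rt, degassed solvents
Reagents that add atoms: none
Why: Catalytic hydrogenolysis of all seven O-benzyl groups, the alkyl benzyl ether at O3 included; under neutral conditions at ambient pressure the phenolic ester and the cyclic benzylic ether C2–O1 should stay intact, and neither stereocentre is involved.

## Compound list

1 | 5-fluororesorcinol (5-fluorobenzene-1,3-diol) | Oc1cc(O)cc(F)c1 | starting material
2 | 3-(benzyloxy)-5-fluorophenol | Oc1cc(F)cc(OCc2ccccc2)c1 | intermediate
3 | [3-(benzyloxy)-5-fluorophenoxy]tri(propan-2-yl)silane | CC(C)[Si](Oc1cc(F)cc(OCc2ccccc2)c1)(C(C)C)C(C)C | intermediate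
4 | 3,4-bis(benzyloxy)benzaldehyde | O=Cc1ccc(OCc2ccccc2)c(OCc2ccccc2)c1 | starting material
5 | rac-1-[3,4-bis(benzyloxy)phenyl]prop-2-en-1-ol | OC(C=C)c1ccc(OCc2ccccc2)c(OCc2ccccc2)c1 | intermediate
6 | (R)-[3,4-bis(benzyloxy)phenyl][(2S)-oxiran-2-yl]methanol | O[C@H](c1ccc(OCc2ccccc2)c(OCc2ccccc2)c1)[C@@H]1CO1 | intermediate
7 | 2-{(R)-[3,4-bis(benzyloxy)phenyl][(2S)-oxiran-2-yl]methoxy}oxane (two epimers at the acetal carbon) | C1CCCC(O1)O[C@H](c1ccc(OCc2ccccc2)c(OCc2ccccc2)c1)[C@@H]1CO1 | intermediate
8 | [2-(benzyloxy)-6-fluoro-4-{[tri(propan-2-yl)silyl]oxy}phenyl]lithium | [Li]c1c(F)cc(O[Si](C(C)C)(C(C)C)C(C)C)cc1OCc1ccccc1 | intermediate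
9 | (1R,2S)-1-[3,4-bis(benzyloxy)phenyl]-3-[2-(benzyloxy)-6-fluoro-4-{[tri(propan-2-yl)silyl]oxy}phenyl]-1-(oxan-2-yloxy)propan-2-ol (two epimers at the acetal carbon) | C1CCCC(O1)O[C@H](c1ccc(OCc2ccccc2)c(OCc2ccccc2)c1)[C@@H](O)Cc1c(F)cc(O[Si](C(C)C)(C(C)C)C(C)C)cc1OCc1ccccc1 | intermediate
10 | 2-{(1R,2S)-2-(benzyloxy)-1-[3,4-bis(benzyloxy)phenyl]-3-[2-(benzyloxy)-6-fluoro-4-{[tri(propan-2-yl)silyl]oxy}phenyl]propoxy}oxane (two epimers at the acetal carbon) | C1CCCC(O1)O[C@H](c1ccc(OCc2ccccc2)c(OCc2ccccc2)c1)[C@@H](OCc1ccccc1)Cc1c(F)cc(O[Si](C(C)C)(C(C)C)C(C)C)cc1OCc1ccccc1 | intermediate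
11 | (1R,2S)-2-(benzyloxy)-1-[3,4-bis(benzyloxy)phenyl]-3-[2-(benzyloxy)-6-fluoro-4-{[tri(propan-2-yl)silyl]oxy}phenyl]propan-1-ol | O[C@H](c1ccc(OCc2ccccc2)c(OCc2ccccc2)c1)[C@@H](OCc1ccccc1)Cc1c(F)cc(O[Si](C(C)C)(C(C)C)C(C)C)cc1OCc1ccccc1 | intermediate
12 | potassium (1R,2S)-2-(benzyloxy)-1-[3,4-bis(benzyloxy)phenyl]-3-[2-(benzyloxy)-6-fluoro-4-{[tri(propan-2-yl)silyl]oxy}phenyl]propan-1-olate | [K+].[O-][C@H](c1ccc(OCc2ccccc2)c(OCc2ccccc2)c1)[C@@H](OCc1ccccc1)Cc1c(F)cc(O[Si](C(C)C)(C(C)C)C(C)C)cc1OCc1ccccc1 | intermediate
13 | (2R,3S)-3,5-bis(benzyloxy)-2-[3,4-bis(benzyloxy)phenyl]-7-{[tri(propan-2-yl)silyl]oxy}-3,4-dihydro-2H-1-benzopyran | CC(C)[Si](C(C)C)(C(C)C)Oc1cc(OCc3ccccc3)c2c(c1)O[C@H](c1ccc(OCc3ccccc3)c(OCc3ccccc3)c1)[C@@H](OCc1ccccc1)C2 | intermediate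
14 | (2R,3S)-3,5-bis(benzyloxy)-2-[3,4-bis(benzyloxy)phenyl]-3,4-dihydro-2H-1-benzopyran-7-ol | Oc1cc(OCc3ccccc3)c2c(c1)O[C@H](c1ccc(OCc3ccccc3)c(OCc3ccccc3)c1)[C@@H](OCc1ccccc1)C2 | intermediate
15 | 3,4,5-tris(benzyloxy)benzoic acid | O=C(O)c1cc(OCc2ccccc2)c(OCc2ccccc2)c(OCc2ccccc2)c1 | starting material
16 | (2R,3S)-3,5-bis(benzyloxy)-2-[3,4-bis(benzyloxy)phenyl]-3,4-dihydro-2H-1-benzopyran-7-yl 3,4,5-tris(benzyloxy)benzoate | O=C(Oc1cc(OCc3ccccc3)c2c(c1)O[C@H](c1ccc(OCc3ccccc3)c(OCc3ccccc3)c1)[C@@H](OCc1ccccc1)C2)c1cc(OCc2ccccc2)c(OCc2ccccc2)c(OCc2ccccc2)c1 | intermediate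
17 | (2R,3S)-2-(3,4-dihydroxyphenyl)-3,5-dihydroxy-3,4-dihydro-2H-1-benzopyran-7-yl 3,4,5-trihydroxybenzoate | O=C(Oc1cc(O)c2c(c1)O[C@H](c1ccc(O)c(O)c1)[C@@H](O)C2)c1cc(O)c(O)c(O)c1 | target

## Step count and risks

Total: 12 steps. Longest linear sequence: 10 steps (4 to 17, steps 3 to 12). The ring A branch (1 to 3, two steps) joins at step 6, and acid 15 is used as bought.

**Step 9 (key step).**
- What may go wrong: slow fluoride displacement on an arene that carries two oxygen donors. At the temperature then needed, transfer of the silyl group from O7 to the alkoxide could overtake ring closure.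
- Fallback: the donor silyl ether is exchanged for an electron-withdrawing sulfonate before closure. It sets out from 11. Bu4NF/AcOH in THF would give the phenol–alcohol 3-(benzyloxy)-4-{(2S,3R)-2-(benzyloxy)-3-[3,4-bis(benzyloxy)phenyl]-3-hydroxypropyl}-5-fluorophenol F1. TsCl with K2CO3 in acetone should sulfonylate only the phenol, to the aryl 4-methylbenzenesulfonate F2. KH in THF would then close ring C on the more electrophilic arene, to the 7-O-sulfonyl flavan F3. KOH in MeOH/THF at 60 °C would cleave the aryl sulfonate. The fallback comes back to the route at 14.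

**Step 6.**
- What may go wrong: incomplete or misdirected metalation (at a benzylic OCH2 or next to the silyl ether), loss of LiF from 8 to an aryne on slight warming, or rearrangement of the BF3-activated epoxide before C–C bond formation.
- Fallback: the aryllithium is made by bromine–lithium exchange on a bromide of defined position, which is fast at −78 °C and needs no directing effects. It sets out from 1. NBS (1 equiv) in MeCN at 0 °C should brominate ortho to one hydroxyl and para to the other, to 4-bromo-5-fluorobenzene-1,3-diol F4. iPr3SiCl/imidazole at 0 °C should silylate the unhindered hydroxyl para to bromine, to 2-bromo-3-fluoro-5-{[tri(propan-2-yl)silyl]oxy}phenol F5. Mitsunobu etherification (BnOH, PPh3, DIAD) would give [3-(benzyloxy)-4-bromo-5-fluorophenoxy]tri(propan-2-yl)silane F6. n-BuLi in THF at −78 °C then gives 8, where the fallback rejoins the route; it replaces steps 1 and 2 as well.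

**Step 4.**
- What may go wrong: too small a rate difference between the enantiomers of this terminal aryl vinyl carbinol, so that the epoxide formed near half conversion is not enantiopure enough; or titanium-promoted opening of the terminal epoxide over long reaction times.
- Fallback: resolution and epoxidation are separated. It sets out from 5. Immobilised Candida antarctica lipase B with vinyl acetate in toluene should acylate the (R)-enantiomer, to (1R)-1-[3,4-bis(benzyloxy)phenyl]prop-2-en-1-yl acetate F8, and leave (1S)-1-[3,4-bis(benzyloxy)phenyl]prop-2-en-1-ol F7. F7 is then epoxidised with the same Ti(OiPr)4/D-(−)-diisopropyl tartrate system and a full equivalent of t-BuOOH (matched pair, run to completion). The fallback comes back at 6.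

**Step 7.**
- What may go wrong: attack of the C3 alkoxide on the fluorinated carbon (five-ring closure to a dihydrobenzofuran) in competition with O-benzylation.
- Fallback: benzyl transfer under neutral conditions with no alkoxide formed, using 2-benzyloxy-1-methylpyridinium triflate and MgO in PhCF3 at 85 °C. It sets out from 9 and comes back at 10; no new compound lies on its way.

## Further compounds

F1 | step 9 | 3-(benzyloxy)-4-{(2S,3R)-2-(benzyloxy)-3-[3,4-bis(benzyloxy)phenyl]-3-hydroxypropyl}-5-fluorophenol | O[C@H](c1ccc(OCc2ccccc2)c(OCc2ccccc2)c1)[C@@H](OCc1ccccc1)Cc1c(F)cc(O)cc1OCc1ccccc1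
F2 | step 9 | 3-(benzyloxy)-4-{(2S,3R)-2-(benzyloxy)-3-[3,4-bis(benzyloxy)phenyl]-3-hydroxypropyl}-5-fluorophenyl 4-methylbenzenesulfonate | O[C@H](c1ccc(OCc2ccccc2)c(OCc2ccccc2)c1)[C@@H](OCc1ccccc1)Cc1c(F)cc(OS(=O)(=O)c2ccc(C)cc2)cc1OCc1ccccc1
F3 | step 9 | (2R,3S)-3,5-bis(benzyloxy)-2-[3,4-bis(benzyloxy)phenyl]-3,4-dihydro-2H-1-benzopyran-7-yl 4-methylbenzenesulfonate | Cc1ccc(cc1)S(=O)(=O)Oc1cc(OCc3ccccc3)c2c(c1)O[C@H](c1ccc(OCc3ccccc3)c(OCc3ccccc3)c1)[C@@H](OCc1ccccc1)C2
F4 | step 6 | 4-bromo-5-fluorobenzene-1,3-diol | Oc1cc(O)c(Br)c(F)c1
F5 | step 6 | 2-bromo-3-fluoro-5-{[tri(propan-2-yl)silyl]oxy}phenol | CC(C)[Si](Oc1cc(O)c(Br)c(F)c1)(C(C)C)C(C)C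
F6 | step 6 | [3-(benzyloxy)-4-bromo-5-fluorophenoxy]tri(propan-2-yl)silane | CC(C)[Si](Oc1cc(OCc2ccccc2)c(Br)c(F)c1)(C(C)C)C(C)C
F7 | step 4 | (1S)-1-[3,4-bis(benzyloxy)phenyl]prop-2-en-1-ol | O[C@H](c1ccc(OCc2ccccc2)c(OCc2ccccc2)c1)C=C
F8 | step 4 | (1R)-1-[3,4-bis(benzyloxy)phenyl]prop-2-en-1-yl acetate | CC(=O)O[C@@H](c1ccc(OCc2ccccc2)c(OCc2ccccc2)c1)C=C
F0 | step 7 | none | none
A1 | alternative 1 | 2-[2-(benzyloxy)-4-(methoxymethoxy)-6-(prop-2-en-1-yloxy)phenyl]acetaldehyde | O=CCc1c(OCC=C)cc(OCOC)cc1OCc1ccccc1
A2 | alternative 1 | 1,2-bis(benzyloxy)-4-(bromomethyl)benzene | BrCc1ccc(OCc2ccccc2)c(OCc2ccccc2)c1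
A3 | alternative 1 | (2R,5R)-2,5-dimethylthiolane | C[C@@H]1CC[C@@H](C)S1
A4 | alternative 1 | (2S,3S)-2-[3,4-bis(benzyloxy)phenyl]-3-{[2-(benzyloxy)-4-(methoxymethoxy)-6-(prop-2-en-1-yloxy)phenyl]methyl}oxirane | COCOc1cc(OCC=C)c(C[C@@H]2O[C@H]2c2ccc(OCc3ccccc3)c(OCc3ccccc3)c2)c(OCc2ccccc2)c1
A5 | alternative 2 | 3,5-dihydroxy-4-(hydroxymethyl)phenyl 3,4,5-tris(benzyloxy)benzoate | O=C(Oc1cc(O)c(CO)c(O)c1)c1cc(OCc2ccccc2)c(OCc2ccccc2)c(OCc2ccccc2)c1
A6 | alternative 2 | benzyl (E)-2-[3,4-bis(benzyloxy)phenyl]ethenyl carbonate | O=C(OCc1ccccc1)O/C=C/c1ccc(OCc2ccccc2)c(OCc2ccccc2)c1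
A7 | alternative 2 | (2R,3S)-3-{[(benzyloxy)carbonyl]oxy}-2-[3,4-bis(benzyloxy)phenyl]-5-hydroxy-3,4-dihydro-2H-1-benzopyran-7-yl 3,4,5-tris(benzyloxy)benzoate | O=C(Oc1cc(O)c2c(c1)O[C@H](c1ccc(OCc3ccccc3)c(OCc3ccccc3)c1)[C@@H](OC(=O)OCc1ccccc1)C2)c1cc(OCc3ccccc3)c(OCc3ccccc3)c(OCc3ccccc3)c1
A8 | alternative 3 | benzyl 3-{(R)-[3,4-bis(benzyloxy)phenyl][(2S)-oxiran-2-yl]methoxy}-5-{[tri(propan-2-yl)silyl]oxy}phenyl carbonate | CC(C)[Si](C(C)C)(C(C)C)Oc1cc(OC(=O)OCc2ccccc2)cc(c1)O[C@H](c1ccc(OCc2ccccc2)c(OCc2ccccc2)c1)[C@@H]1CO1
A9 | alternative 3 | benzyl (2R,3S)-2-[3,4-bis(benzyloxy)phenyl]-3-hydroxy-7-{[tri(propan-2-yl)silyl]oxy}-3,4-dihydro-2H-1-benzopyran-5-yl carbonate | CC(C)[Si](C(C)C)(C(C)C)Oc1cc(OC(=O)OCc3ccccc3)c2c(c1)O[C@H](c1ccc(OCc3ccccc3)c(OCc3ccccc3)c1)[C@@H](O)C2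
A10 | alternative 3 | gold trichloride | Cl[Au](Cl)Cl
A11 | alternative 3 | silver trifluoromethanesulfonate | [Ag+].[O-]S(=O)(=O)C(F)(F)F
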